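No target can pile up for ever in a flask that also destroys it, and the readings suggest that these flasks do.

in all of them: gas 56 mM (held)
- north: starting material 1 M; second substrate 1.5 equiv; free catalyst 0.12 mol%; temperature 100 °C; run made earlier
- north-east: starting material 2 M; second substrate 1 equiv; free catalyst 0.12 mol%; temperature 100 °C; run made earlier
- eta: starting material 1.0 M; second substrate 1.00 equiv; free catalyst 0.12 mol%; temperature 100 °C; time 12 min
- beta: starting material 1.0 M; second substrate 1.00 equiv; free catalyst 0.03 mol%; temperature 115 °C; time 12 min

| run | time / min | target / % | starting material / % |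
|---|---|---|---|
| north | 0.417 | 2.7 | 98.0 |
| north | 0.833 | 3.6 | 95.5 |
| north | 1.33 | 7.9 | 92.2 |
| north | 1.50 | 6.4 | 90.5 |
| north | 2.00 | 8.4 | 89.0 |
| north | 2.50 | 10.6 | 85.6 |
| north-east | 0.417 | 2.3 | 96.8 |
| north-east | 0.833 | 5.3 | 93.1 |
| north-east | 1.33 | 7.4 | 88.8 |
| north-east | 1.50 | 10.0 | 88.7 |
| north-east | 2.00 | 11.1 | 85.4 |
| north-east | 2.50 | 13.0 | 79.8 |

(scatter of a reading: 1 percentage point)

- the numbers in the tables scatter by 1 percentage point (one standard deviation)
- at the start none of the gas is in solution
- the earlier runs do not show what temperature does; that part of a forecast is a guess

- the winner by amount of target, in percent of the starting material charged; "neither" if no more than 2 percentage points parts them (eta / beta / neither)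
- how much target is there at the end, in percent of the starting material charged: eta
- how much target is there at the end, in percent of the starting material charged: beta

At the last reading of the north run, target P and starting material together fall short of the charge by a gap g of 3.80%. In the north run the gap starts near nought and grows, though each gap carries the scatter of two readings. I read it as a side product that holds one target and one starting material, each counted in the gap. The target then behaves like a tank with inflow r and a drain of time constant τ, which shortens as starting material A rises:

dP/dt = r − P/τ

While P still climbs straight, its mean is half its end value and g grows at twice P/τ, so g = Pt/τ. From the last readings: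

r = P/t = 0.0424 M min⁻¹ (north)

τ = Pt/g = 6.97 min (north), 4.51 min (north-east)

Scaled by the mean of A to 1.0 M, these give τc = 7.29 min.

The ceiling H, the level at which the drain equals the inflow (a quasi-steady state), is the quantity to carry:

H = rτc = 30.9% of the charge

Eta looks nearly like the north run, with the same catalyst and less second substrate, so I keep r. The north run stops at 2.50 min, shorter than τc, so its line is still straight. Eta runs 12 min, longer than τc, so it bends. A first pass gives 25.0%. By the balance, A in eta then averages a = 0.616 of its charge, which lifts the ceiling:

P = (H/a)(1 − exp(−at/τc)) = 32.0%

Beta has a quarter of the catalyst. I take r in proportion to it and guess that heat speeds inflow and drain alike, which leaves H untouched. With A averaging 0.7 of its charge and the lag assumed nearly over, I put beta at 11.0%, so by my reckoning eta holds more than beta.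

The forecast names eta too, but differs from me with 24% for eta and 18% for beta, and its own warning reads “The temperature effect is a guess”.

The answer to the first question is eta, with 35.2% of target in eta against 11.5% in beta.

    starting material + free catalyst ⇌ catalyst intermediate A (K = 285 M⁻¹, k = 97.4 M⁻¹ min⁻¹, Ea = 45.0 kJ mol⁻¹, ΔH = −21.0 kJ mol⁻¹)
    reagent + catalyst intermediate A → free catalyst + target (k = 8370 M⁻¹ min⁻¹, Ea = 50.0 kJ mol⁻¹)
    second substrate + free catalyst ⇌ catalyst intermediate B (K = 0.505 M⁻¹, k = 443 M⁻¹ min⁻¹, Ea = 49.0 kJ mol⁻¹, ΔH = −34.0 kJ mol⁻¹)
    reagent + catalyst intermediate B → free catalyst + second product (k = 2760 M⁻¹ min⁻¹, Ea = 39.0 kJ mol⁻¹)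
    starting material + target → side product (k = 0.132 M⁻¹ min⁻¹, Ea = 62.0 kJ mol⁻¹)
    gas ⇌ reagent, rate k6*(csat - [reagent]) (kL = 4.86 min⁻¹)
    (constants at 100 °C)

Of the two settings that part beta from eta, the loading of free catalyst has the largest single effect: beta given eta's loading holds 37.3% instead of 11.5%. With 49% of the starting material left unbound at the end of beta, and A taken as the mean of start and end, beta's ceiling becomes 10.3%, against the 11.5% it holds. A neighbour of beta, charged with 0.018 mol% of free catalyst, keeps 66% of its starting material unbound, which gives a ceiling of 5.60%, and that flask holds 6.98%.

All runs come from a simulation for an exercise; noise was put on by code.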